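# Proposed synthesis of (3S,6R)-6-[(6E)-hexadec-6-en-4-yn-1-yl]-6-methoxy-1,2-dioxane-3-acetic acid (18)

## The problem

Target 18 is a 1,2-dioxane (O1, O2, C3–C6) in which C3 carries a hydrogen and a CH2CO2H arm and C6 is a peroxyketal carbon carrying OMe and a sixteen-carbon chain with a 4-yne and a 6E-ene. There are two stereocentres, 3S and 6R: C6 is a ketal centre that acid can re-set, whereas C3 is a secondary C–O centre that nothing later can correct, so C3 must carry the absolute configuration and then steer C6 through the ring. In the chair the target has OMe axial and both carbon substituents equatorial, the anomerically favoured arrangement, which places OMe cis to the C3 arm. Four groups limit the chemistry: the O–O bond (attacked by phosphines, low-valent metals, hydrides and radicals), the peroxyketal (exchanges under acid), the C3–O bond β to the carboxyl group (lost by E1cB under base) and the enyne (tolerates neither singlet oxygen, peracid nor any alkene reduction). The oxidants must therefore be used before the enyne exists, and the ring must be saturated without a hydrogenation. The enabling feature is that the C6 oxygen and the carboxyl carbon of the C3 arm lie on the same face of the dioxane, so that joining them gives an O–C(=O)–CH2 bridge from C6 to C3, a 2,6,7-trioxabicyclo[3.2.2]nonan-3-one. That lactone is the Baeyer–Villiger product of a 2,3-dioxabicyclo[2.2.2]octan-5-one, itself the singlet-oxygen adduct of a cyclohexadienol ether, so the carboxyl carbon, the arm CH2 and C3–C6 are the six carbons of a cyclohexenone.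

## Retrosynthesis

**18 to 13 and 16.** The acid is masked as methyl ester 17, and the C(sp)–C(sp2) bond between the alkyne and the E-alkene is cut. This gives terminal alkyne 13 and (E)-1-iodoundec-1-ene 16. A cut at the alkene (olefination) would need an ynal and strong base on the peroxide fragment; a cut at the propargylic carbon would need an acetylide next to an ester. The chosen cut removes eleven carbons and the only group that cannot survive singlet oxygen and peracid. The forward coupling must spare the O–O bond, and the final saponification must spare the β-peroxy ester.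

**13 to 10.** Alkyne 13 comes from its silyl-protected form 12. In 12 the C6–OMe bond and the ester O–CH3 bond are cut and the two oxygen functions are tied together as the C6–O–C(=O) bridge of lactone 10. The neighbouring cut, C6–O1 (hydroperoxide adding to a ketone), would need a free secondary hydroperoxide at C3 and a separate construction of the acid. The lactone cut gives ketal and carboxyl at their final oxidation levels from one functional group. The bridge can only exist for the cis arrangement, so it agrees with the target. The forward solvolysis must place OMe cis to the arm; this is asked of anomeric control from C3, since C6 passes through a peroxycarbenium ion.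

**10 to 9.** The C6–O(acyl) bond is cut and the C6–C(=O) bond restored (Baeyer–Villiger retron). Ketone 9 has an all-carbon two-atom bridge and is a cyclohexanone spanned 1,4 by a peroxide. Oxygen insertion on the other side of the carbonyl would give a CH2–O ester and is useless. The forward reaction must therefore make the peroxy-bearing tertiary bridgehead migrate, not the methylene.

**9 to 6.** Ketone 9 is one enantiomer of racemate 8, obtained by chromatographic resolution. In 8 the ketone is written as its silyl enol ether 7, and both C–O bonds of the peroxide are cut ([4+2] retron) to give 2-silyloxy-1,3-cyclohexadiene 6 and oxygen. The alternative, closing the peroxide by conjugate addition of a hydroperoxide to a cyclohexenone, runs uphill toward the strained bicycle. The cycloaddition brings in both oxygens at once and leaves C4–C5 saturated. The forward reaction must be periselective for [4+2], and the ketone must be released without passing through an enolate.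

**6 to 3 and 2.** Diene 6 is the kinetic silyl dienol ether of 6-alkylcyclohexenone 5. The bond between the ring α′ carbon and the first chain carbon is cut, giving cyclohex-2-en-1-one 3 (as its cross-conjugated enolate 4) and iodide 2. Iodide 2 comes from commercial chloride 1 by halide exchange. The stereocentre made in 5 is irrelevant because it becomes sp2 in 6.

**16 to 14.** The C–I bond is cut; syn hydrometalation of undec-1-yne 14 (through alkenylzirconocene 15) and iodinolysis fix the E geometry.

## Roads not taken

**Alternative 1: auxiliary-directed singlet-oxygen cycloaddition on an open-chain dienol ether.**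
- Cut: both ring C–O bonds, at C3 and C6. Dienol ether A1, carrying a trans-2-phenylcyclohexyl group (enantiomer chosen for the 3R,6S configuration of A2) on the enol oxygen, would add singlet oxygen to give 3,6-dihydro-1,2-dioxine A2.
- Merits: the peroxide ring and C3 are made in one step, and the auxiliary would give absolute control without a resolution. In that respect this road is better than the chosen one, which discards half of ketone 8.
- Weak points: A1 is acyclic and must reach the s-cis conformation, so [2+2] addition at the enol ether and ene reactions compete. The centre next to the auxiliary (C6) is a ketal that is erased later, so the auxiliary's real task is 1,4-induction to C3, which is expected to be modest.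
- After the key step, A2 still needs diimide saturation of the ring alkene, ketal exchange to OMe, removal of the benzyl-type ether, oxidation and alkyne homologation under base, desilylation and a two-stage oxidation of the arm, and only then the enyne coupling.
- Comparison: against the missing resolution, the chosen plan sets a far shorter end-game, a ring that is saturated from the start, and an arm that is born at the carboxyl oxidation level.

**Alternative 2: peroxycarbenium–cyclopropane [3+3] annulation.**
- Cut: C3–C4 and C6–O1. Silylperoxy acetal A3 would be ionised by Me3SiOTf; methoxycyclopropane A4 would attack through a methylene carbon, open to an oxocarbenium ion at C6, and be closed by the silylperoxy oxygen to give A5, which is identical with 12.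
- Merits: this is the most convergent road. It would reach the common intermediate in about half the steps of the chosen plan and share its end-game, so in step economy it is clearly better.
- Weak points: the reactivity is unestablished, since an unactivated methoxycyclopropane is a weak three-carbon nucleophile for a peroxycarbenium ion, and ring opening of A4 by the silyl triflate or fragmentation of the cation can intervene. Enantiocontrol by a chiral catalyst over a peroxycarbenium ion pair is also unestablished. Run racemic, A5 would need the same kind of resolution as 8, and its C6 would rest on the same anomeric argument.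
- Comparison: against the shorter sequence, the chosen plan sets a single unproven event (the migration in step 6), which has a close analogue and a substrate that comes from a dependable cycloaddition.

**Alternative 3: acid-triggered hydroperoxide unmasking and peroxyketal closure.**
- Cut: C6–O1 and C6–OMe. In open-chain ketone A6 the C3 hydroperoxide is masked as a 2-methoxyprop-2-yl peroxyketal. Acid in methanol would free it, add it to the C6 ketone and methylate the hemiketal, giving dioxane A7.
- Merits: the ring closure is of a well-known type, and C3 can be set in the open chain from an enantiopure secondary alcohol. In precedent and in absolute control this road is better than the chosen one.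
- Weak points: introducing a secondary hydroperoxide with clean inversion is sluggish and competes with elimination. A6 needs a long linear assembly with several protecting groups. The hydroxyethyl arm of A7 must be deprotected and oxidised twice with the peroxide in place.
- Comparison: the chosen plan sets against this its brevity and the direct formation of the carboxyl group, and accepts a new key step and a resolution.

Key step: step 6

Assumption: the ketal centre C6 is taken to be set in step 7 under anomeric control from C3 (OMe axial, both carbon substituents equatorial, hence cis to the C3 arm), not carried over from lactone 10.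

Remark: racemic compounds with a single stereocentre, the epimer mixture F3 and the bridged bicycles 7, 8 and F5 (whose ring system allows only one relative configuration) are written with stereo-free SMILES; the cis racemate F4 is written as both of its enantiomers.

## Route

Step 1
Reactants: 1 (5-chloropent-1-yn-1-yl)trimethylsilane
Product: 2 (5-iodopent-1-yn-1-yl)trimethylsilane
Conditions: NaI, acetone, reflux
Reagents that add atoms: sodium iodide, [Na+].[I-]
Why: Finkelstein halide exchange (SN2) driven by precipitation of NaCl; the iodide is needed because the enolate alkylation of step 2 is too slow with the chloride.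

Step 2
Reactants: 3 cyclohex-2-en-1-one; 2 (5-iodopent-1-yn-1-yl)trimethylsilane
Product: 5 racemic 6-[5-(trimethylsilyl)pent-4-yn-1-yl]cyclohex-2-en-1-one, via lithium cyclohexa-1,5-dien-1-olate 4 (not isolated)
Conditions: LDA, THF, −78 °C; then 2, DMPU, −78 → −20 °C
Reagents that add atoms: lithium diisopropylamide, CC(C)N([Li])C(C)C (its lithium is found in 4 only)
Why: Kinetic deprotonation of the enone removes the α′ proton to give the cross-conjugated dienolate 4, which is C-alkylated by the primary iodide (enolate SN2 alkylation) in the presence of DMPU; the new stereocentre is racemic and becomes sp2 in step 3.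

Step 3
Reactants: 5 racemic 6-[5-(trimethylsilyl)pent-4-yn-1-yl]cyclohex-2-en-1-one
Product: 6 trimethyl({2-[5-(trimethylsilyl)pent-4-yn-1-yl]cyclohexa-1,5-dien-1-yl}oxy)silane
Conditions: TMSCl, LDA, THF, −78 °C (in situ quench); pentane, filtration
Reagents that add atoms: chlorotrimethylsilane, C[Si](C)(C)Cl
Why: Kinetic silyl enol ether formation: LDA removes the remaining α′ hydrogen faster than a γ hydrogen and the cross-conjugated enolate is O-silylated as it forms, so no equilibration to the extended dienolate occurs; the alkynyl C–Si bond is inert.

Step 4
Reactants: 6 trimethyl({2-[5-(trimethylsilyl)pent-4-yn-1-yl]cyclohexa-1,5-dien-1-yl}oxy)silane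
Product: 8 racemic 4-[5-(trimethylsilyl)pent-4-yn-1-yl]-2,3-dioxabicyclo[2.2.2]octan-5-one, via silyl enol ether endoperoxide 7 (not isolated)
Conditions: O2, tetraphenylporphyrin (cat.), visible light, CH2Cl2, −78 °C; then AcOH, THF/H2O, 0 °C
Reagents that add atoms: dioxygen, O=O
Why: Singlet oxygen adds suprafacially across the termini of the s-cis-locked, electron-rich 2-silyloxy-1,3-cyclohexadiene ([4+2] photooxygenation), so both C–O bonds form on one face and only one relative configuration is possible; the enol ether is then cleaved by C-protonation (acid hydrolysis of a silyl enol ether), which releases the ketone without an enolate that would expel the β-peroxide.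

Step 5
Reactants: 8 racemic 4-[5-(trimethylsilyl)pent-4-yn-1-yl]-2,3-dioxabicyclo[2.2.2]octan-5-one
Product: 9 (1S,4R)-4-[5-(trimethylsilyl)pent-4-yn-1-yl]-2,3-dioxabicyclo[2.2.2]octan-5-one
Conditions: preparative chiral SFC, amylose tris(3,5-dimethylphenylcarbamate) phase, CO2/iPrOH, 35 °C
Reagents that add atoms: none
Why: Resolution by chromatography on a polysaccharide chiral stationary phase, which suits a rigid, polar bicyclic ketone; the absolute configuration of the collected enantiomer is to be assigned by vibrational circular dichroism or by correlation with 12, and both stereocentres of the target trace back to this separation.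

Step 6
Reactants: 9 (1S,4R)-4-[5-(trimethylsilyl)pent-4-yn-1-yl]-2,3-dioxabicyclo[2.2.2]octan-5-one
Product: 10 (1R,5S)-1-[5-(trimethylsilyl)pent-4-yn-1-yl]-2,6,7-trioxabicyclo[3.2.2]nonan-3-one
Conditions: mCPBA, Na2HPO4, CH2Cl2, 0 °C → rt
Reagents that add atoms: 3-chloroperbenzoic acid, OOC(=O)c1cccc(Cl)c1
Why: Proposed new method: Baeyer–Villiger oxidation of an α-peroxy ketone, the closest known reaction type being the peracid oxidation of 7-oxabicyclo[2.2.1]heptan-2-ones, in which the oxygen-bearing bridgehead migrates. The peracid adds to the strained bridge carbonyl to give the Criegee adduct, and the alkyl-bearing bridgehead (the future C6 of the dioxane), which is tertiary and carries a peroxide oxygen whose lone pair supports the electron-poor migrating centre, shifts from carbon to oxygen as 3-chlorobenzoate leaves. No ring is closed from an open chain: the cyclohexanone ring of the [2.2.2] cage is expanded by one oxygen to the seven-membered lactone of the [3.2.2] skeleton, which relieves eclipsing strain. No stereocentre is created; the migrating carbon keeps its configuration, so the two bridgeheads of 10 are those of 9. The step needs regioselectivity (bridgehead over the ring methylene), secured by the higher substitution and the α-oxygen of the bridgehead, and chemoselectivity, secured by the inertness of a silylated alkyne and a dialkyl peroxide to peracid. Solid Na2HPO4 takes up 3-chlorobenzoic acid so that the acyloxy peroxyketal of 10 is not ionised, while no base strong enough to enolise 9 toward its methylene and open the peroxide is present.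

Step 7
Reactants: 10 (1R,5S)-1-[5-(trimethylsilyl)pent-4-yn-1-yl]-2,6,7-trioxabicyclo[3.2.2]nonan-3-one
Product: 12 methyl 2-[(3S,6R)-6-methoxy-6-[5-(trimethylsilyl)pent-4-yn-1-yl]-1,2-dioxan-3-yl]acetate, via methoxy ketal acid 11 (not isolated)
Conditions: TsOH·H2O (cat.), MeOH, 0 °C → rt
Reagents that add atoms: methanol, CO
Why: Acid-catalysed solvolysis of the acyloxy peroxyketal: loss of the carboxyl group from C6 gives a ring peroxycarbenium ion that methanol captures (transketalisation), and the freed acid 11 undergoes Fischer esterification; C6 is a reversible ketal centre and, by axial attack and by acid equilibration alike, should settle with OMe axial and both carbon substituents equatorial, which is cis to the C3 arm, i.e. (6R), with C3 as the controlling element.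

Step 8
Reactants: 12 methyl 2-[(3S,6R)-6-methoxy-6-[5-(trimethylsilyl)pent-4-yn-1-yl]-1,2-dioxan-3-yl]acetate
Product: 13 methyl 2-[(3S,6R)-6-methoxy-6-(pent-4-yn-1-yl)-1,2-dioxan-3-yl]acetate
Conditions: K2CO3 (0.2 equiv), MeOH, 0 °C
Reagents that add atoms: none
Why: Protodesilylation of the alkynyl C–Si bond by catalytic methoxide; this base at 0 °C is too weak to enolise the ester toward loss of the β-peroxide, and the peroxyketal is stable to base.

Step 9
Reactants: 14 undec-1-yne
Product: 16 (1E)-1-iodoundec-1-ene, via alkenylzirconocene chloride 15 (not isolated)
Conditions: Cp2Zr(H)Cl, CH2Cl2, rt; then I2, 0 °C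
Reagents that add atoms: chlorobis(cyclopentadienyl)hydridozirconium, [H][Zr](Cl)(C1C=CC=C1)C1C=CC=C1; iodine, II
Why: Hydrozirconation adds Zr–H syn with zirconium on the terminal carbon, and iodinolysis of the C–Zr bond proceeds with retention, so only the E iodoalkene should form.

Step 10
Reactants: 13 methyl 2-[(3S,6R)-6-methoxy-6-(pent-4-yn-1-yl)-1,2-dioxan-3-yl]acetate; 16 (1E)-1-iodoundec-1-ene
Product: 17 methyl 2-[(3S,6R)-6-[(6E)-hexadec-6-en-4-yn-1-yl]-6-methoxy-1,2-dioxan-3-yl]acetate
Conditions: Pd(PPh3)4 (cat.), CuI (cat.), iPr2NH, THF, rt, degassed
Reagents that add atoms: none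
Why: Sonogashira coupling: oxidative addition of the alkenyl iodide to zerovalent palladium, transmetalation from the copper acetylide and reductive elimination form the C(sp)–C(sp2) bond with retention of the E geometry; at room temperature a tertiary dialkyl peroxyketal is not expected to be reduced, and neither stereocentre is touched.

Step 11
Reactants: 17 methyl 2-[(3S,6R)-6-[(6E)-hexadec-6-en-4-yn-1-yl]-6-methoxy-1,2-dioxan-3-yl]acetate
Product: 18 2-[(3S,6R)-6-[(6E)-hexadec-6-en-4-yn-1-yl]-6-methoxy-1,2-dioxan-3-yl]acetic acid
Conditions: LiOH, THF/H2O, 0 °C → rt; then 0.1 M HCl to pH 4, 0 °C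
Reagents that add atoms: lithium hydroxide, [Li+].[OH-]
Why: Saponification of the methyl ester by acyl substitution; the peroxyketal is base-stable, the cold, short exposure limits E1cB loss of the β-peroxide, and the brief mild acidification should leave the ketal and both stereocentres unchanged.

## Compound list

1 | (5-chloropent-1-yn-1-yl)trimethylsilane | C[Si](C)(C)C#CCCCCl | starting material
2 | (5-iodopent-1-yn-1-yl)trimethylsilane | C[Si](C)(C)C#CCCCI | intermediate
3 | cyclohex-2-en-1-one | O=C1C=CCCC1 | starting material
4 | lithium cyclohexa-1,5-dien-1-olate | [Li]OC1=CCCC=C1 | intermediate (not isolated)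
5 | racemic 6-[5-(trimethylsilyl)pent-4-yn-1-yl]cyclohex-2-en-1-one | O=C1C=CCCC1CCCC#C[Si](C)(C)C | intermediate
6 | trimethyl({2-[5-(trimethylsilyl)pent-4-yn-1-yl]cyclohexa-1,5-dien-1-yl}oxy)silane | C[Si](C)(C)C#CCCCC1=C(O[Si](C)(C)C)C=CCC1 | intermediate
7 | racemic trimethyl({1-[5-(trimethylsilyl)pent-4-yn-1-yl]-2,3-dioxabicyclo[2.2.2]oct-5-en-6-yl}oxy)silane | C[Si](C)(C)C#CCCCC1(C(O[Si](C)(C)C)=C2)CCC2OO1 | intermediate (not isolated)
8 | racemic 4-[5-(trimethylsilyl)pent-4-yn-1-yl]-2,3-dioxabicyclo[2.2.2]octan-5-one | C[Si](C)(C)C#CCCCC1(C(=O)C2)CCC2OO1 | intermediate
9 | (1S,4R)-4-[5-(trimethylsilyl)pent-4-yn-1-yl]-2,3-dioxabicyclo[2.2.2]octan-5-one | C[Si](C)(C)C#CCCC[C@]1(C(=O)C2)CC[C@@H]2OO1 | intermediate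
10 | (1R,5S)-1-[5-(trimethylsilyl)pent-4-yn-1-yl]-2,6,7-trioxabicyclo[3.2.2]nonan-3-one | C[Si](C)(C)C#CCCC[C@]1(OC(=O)C2)CC[C@@H]2OO1 | intermediate
11 | 2-[(3S,6R)-6-methoxy-6-[5-(trimethylsilyl)pent-4-yn-1-yl]-1,2-dioxan-3-yl]acetic acid | C[Si](C)(C)C#CCCC[C@]1(OC)CC[C@@H](CC(=O)O)OO1 | intermediate (not isolated)
12 | methyl 2-[(3S,6R)-6-methoxy-6-[5-(trimethylsilyl)pent-4-yn-1-yl]-1,2-dioxan-3-yl]acetate | C[Si](C)(C)C#CCCC[C@]1(OC)CC[C@@H](CC(=O)OC)OO1 | intermediate
13 | methyl 2-[(3S,6R)-6-methoxy-6-(pent-4-yn-1-yl)-1,2-dioxan-3-yl]acetate | C#CCCC[C@]1(OC)CC[C@@H](CC(=O)OC)OO1 | intermediate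
14 | undec-1-yne | CCCCCCCCCC#C | starting material
15 | chlorobis(cyclopentadienyl)[(1E)-undec-1-en-1-yl]zirconium | CCCCCCCCC/C=C/[Zr](Cl)(C1C=CC=C1)C1C=CC=C1 | intermediate (not isolated)
16 | (1E)-1-iodoundec-1-ene | CCCCCCCCC/C=C/I | intermediate
17 | methyl 2-[(3S,6R)-6-[(6E)-hexadec-6-en-4-yn-1-yl]-6-methoxy-1,2-dioxan-3-yl]acetate | CCCCCCCCC/C=C/C#CCCC[C@]1(OC)CC[C@@H](CC(=O)OC)OO1 | intermediate
18 | 2-[(3S,6R)-6-[(6E)-hexadec-6-en-4-yn-1-yl]-6-methoxy-1,2-dioxan-3-yl]acetic acid | CCCCCCCCC/C=C/C#CCCC[C@]1(OC)CC[C@@H](CC(=O)O)OO1 | target

## Step count and least certain steps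

Total: 11 steps. Longest linear sequence: 10 steps (steps 1–8, 10 and 11, from chloride 1); step 9 is a one-step side branch.

**Step 6 (key step, proposed new method).**
- What may go wrong: loss of regiocontrol in the migration (methylene instead of bridgehead), base-induced retro-oxa-Michael opening of the β-peroxy ketone before the peracid adds, or acid-induced ionisation of the acyloxy peroxyketal once formed.
- Fallback, known chemistry, sets out from 6 and comes back at 12. Ozonolysis of the electron-rich silyl enol ether double bond of 6 in CH2Cl2/MeOH at −78 °C cleaves the same ring bond. The oxygen-bearing carbon becomes the carboxyl group, and the carbonyl oxide on the other carbon is trapped by methanol, which should give racemic (2Z)-6-hydroperoxy-6-methoxy-11-(trimethylsilyl)undec-2-en-10-ynoic acid F1 after methanolysis of the silyl ester. Trimethylsilyldiazomethane in methanol would convert acid F1 into racemic methyl (2Z)-6-hydroperoxy-6-methoxy-11-(trimethylsilyl)undec-2-en-10-ynoate F2 without touching the hydroperoxide. In ester F2 the hydroperoxide is then added to the enoate (Et2NH, 2,2,2-trifluoroethanol), closing the 1,2-dioxane as methyl 2-{6-methoxy-6-[5-(trimethylsilyl)pent-4-yn-1-yl]-1,2-dioxan-3-yl}acetate F3 in the form of a racemic mixture of C6 epimers. TsOH in MeOH should equilibrate mixture F3 at the ketal centre to the cis racemate, methyl 2-[(3S,6R)- and (3R,6S)-6-methoxy-6-[5-(trimethylsilyl)pent-4-yn-1-yl]-1,2-dioxan-3-yl]acetate F4 under the same anomeric control as in step 7. Racemate F4 is resolved on the chiral phase of step 5 to give 12.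

**Step 4.**
- What may go wrong: ene reaction or silyl migration instead of [4+2], and above all opening of the bicycle by β-elimination of the peroxide during or after unmasking of the ketone, on the column or on storage.
- Fallback, sets out from 6 and comes back at 12; it changes where the ketone is handled and where the absolute configuration enters. After photooxygenation and acid cleavage of 7, racemic ketone 8 is not isolated. Its dried CH2Cl2 solution is oxidised at once with mCPBA/Na2HPO4 to racemic 1-[5-(trimethylsilyl)pent-4-yn-1-yl]-2,6,7-trioxabicyclo[3.2.2]nonan-3-one F5 in the same flask. Methanolysis of lactone F5 as in step 7 gives the racemic cis ester F4 described under step 6, and the resolution is done at this robust ester stage, returning to 12.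
- If the cycloaddition itself fails, the ozonolytic detour given under step 6 applies, since it never needs the bicycle.

**Step 7.**
- What may go wrong: poor facial selectivity in the capture at C6, giving an epimer mixture, or acid-induced fragmentation of the peroxide (Hock-type cleavage) instead of simple ionisation.
- Fallback, sets out from 10 and comes back at 12; the methyl groups are put on oxygen instead of oxygen on carbon, so C6 is set by the equilibrium of a hemiketal and not by capture of a cation. Hydrolysis of 10 (TsOH cat., THF/H2O, 0 °C) gives 2-[(3S)-6-hydroxy-6-[5-(trimethylsilyl)pent-4-yn-1-yl]-1,2-dioxan-3-yl]acetic acid F6 as a cyclic peroxyhemiketal whose anomers equilibrate by ring–chain tautomerism. Me3OBF4 with 1,8-bis(dimethylamino)naphthalene in CH2Cl2 then methylates the carboxyl group and the anomeric hydroxyl of hemiketal F6 with retention at C6, giving 12.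

**Step 10.**
- What may go wrong: reduction of the O–O bond by low-valent palladium or by free phosphine, and oxidative homocoupling of alkyne 13.
- Fallback, sets out from 13 and comes back at 17; it is free of palladium and phosphine and reverses the polarity of the partners. N-Iodosuccinimide with AgNO3 (cat.) in acetone converts 13 into methyl 2-[(3S,6R)-6-(5-iodopent-4-yn-1-yl)-6-methoxy-1,2-dioxan-3-yl]acetate F7 by electrophilic iodination of the silver acetylide. Iodoalkyne F7 is coupled with alkenylzirconocene 15 (made from 14 as in step 9) in the presence of CuCl in THF, a copper-mediated alkenyl–alkynyl coupling with retention of the alkene geometry, giving 17.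

**Step 2.**
- What may go wrong: proton transfer between enolate and product, over-alkylation, and Michael addition of 4 to 3, all of which are favoured by the slow reaction of an unactivated primary iodide.
- Fallback, sets out from 3 and comes back at 5. Condensation of 3 with 1,1-dimethylhydrazine gives cyclohex-2-en-1-one dimethylhydrazone F8 as a more nucleophilic and less electrophilic enolate precursor. Deprotonation of hydrazone F8 with LDA and alkylation of the azaenolate at the α′ carbon with 2 gives racemic 6-[5-(trimethylsilyl)pent-4-yn-1-yl]cyclohex-2-en-1-one dimethylhydrazone F9 in place of the direct enolate alkylation. Biphasic aqueous oxalic acid/Et2O hydrolyses F9 to 5.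

## Further compounds

F1 | step 6 | racemic (2Z)-6-hydroperoxy-6-methoxy-11-(trimethylsilyl)undec-2-en-10-ynoic acid | OC(=O)/C=C\CCC(OC)(OO)CCCC#C[Si](C)(C)C
F2 | step 6 | racemic methyl (2Z)-6-hydroperoxy-6-methoxy-11-(trimethylsilyl)undec-2-en-10-ynoate | COC(=O)/C=C\CCC(OC)(OO)CCCC#C[Si](C)(C)C
F3 | step 6 | methyl 2-{6-methoxy-6-[5-(trimethylsilyl)pent-4-yn-1-yl]-1,2-dioxan-3-yl}acetate, racemic mixture of C6 epimers | C[Si](C)(C)C#CCCCC1(OC)CCC(CC(=O)OC)OO1
F4 | step 6 | racemate of 12, methyl 2-[(3S,6R)- and (3R,6S)-6-methoxy-6-[5-(trimethylsilyl)pent-4-yn-1-yl]-1,2-dioxan-3-yl]acetate | C[Si](C)(C)C#CCCC[C@]1(OC)CC[C@@H](CC(=O)OC)OO1.C[Si](C)(C)C#CCCC[C@@]1(OC)CC[C@H](CC(=O)OC)OO1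
F5 | step 4 | racemic 1-[5-(trimethylsilyl)pent-4-yn-1-yl]-2,6,7-trioxabicyclo[3.2.2]nonan-3-one | C[Si](C)(C)C#CCCCC1(OC(=O)C2)CCC2OO1
F6 | step 7 | 2-[(3S)-6-hydroxy-6-[5-(trimethylsilyl)pent-4-yn-1-yl]-1,2-dioxan-3-yl]acetic acid (C6 anomers) | C[Si](C)(C)C#CCCCC1(O)CC[C@@H](CC(=O)O)OO1
F7 | step 10 | methyl 2-[(3S,6R)-6-(5-iodopent-4-yn-1-yl)-6-methoxy-1,2-dioxan-3-yl]acetate | IC#CCCC[C@]1(OC)CC[C@@H](CC(=O)OC)OO1
F8 | step 2 | cyclohex-2-en-1-one dimethylhydrazone | CN(C)N=C1C=CCCC1
F9 | step 2 | racemic 6-[5-(trimethylsilyl)pent-4-yn-1-yl]cyclohex-2-en-1-one dimethylhydrazone | CN(C)N=C1C=CCCC1CCCC#C[Si](C)(C)C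
A1 | alternative 1 | tert-butyl{[(3E)-10-[(4-methoxyphenyl)methoxy]-6-[(trans-2-phenylcyclohexyl)oxy]deca-3,5-dien-1-yl]oxy}diphenylsilane (enol ether geometry left open; the SMILES of A1 and A2 omit the configuration of the auxiliary) | COc1ccc(COCCCCC(OC2CCCCC2c2ccccc2)=C/C=C/CCO[Si](c2ccccc2)(c2ccccc2)C(C)(C)C)cc1
A2 | alternative 1 | tert-butyl{2-[(3R,6S)-6-{4-[(4-methoxyphenyl)methoxy]butyl}-6-[(trans-2-phenylcyclohexyl)oxy]-3,6-dihydro-1,2-dioxin-3-yl]ethoxy}diphenylsilane | COc1ccc(COCCCC[C@@]2(OC3CCCCC3c3ccccc3)C=C[C@@H](CCO[Si](c3ccccc3)(c3ccccc3)C(C)(C)C)OO2)cc1
A3 | alternative 2 | methyl 3-methoxy-3-[(triethylsilyl)peroxy]propanoate | COC(=O)CC(OC)OO[Si](CC)(CC)CC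
A4 | alternative 2 | 1-methoxy-1-[5-(trimethylsilyl)pent-4-yn-1-yl]cyclopropane | COC1(CCCC#C[Si](C)(C)C)CC1
A5 | alternative 2 | methyl 2-[(3S,6R)-6-methoxy-6-[5-(trimethylsilyl)pent-4-yn-1-yl]-1,2-dioxan-3-yl]acetate (identical with 12) | C[Si](C)(C)C#CCCC[C@]1(OC)CC[C@@H](CC(=O)OC)OO1
A6 | alternative 3 | (3S)-1-[(tert-butyldiphenylsilyl)oxy]-3-[(2-methoxypropan-2-yl)peroxy]-11-(trimethylsilyl)undec-10-yn-6-one | C[Si](C)(C)C#CCCCC(=O)CC[C@@H](CCO[Si](c1ccccc1)(c1ccccc1)C(C)(C)C)OOC(C)(C)OC
A7 | alternative 3 | tert-butyl{2-[(3S,6R)-6-methoxy-6-[5-(trimethylsilyl)pent-4-yn-1-yl]-1,2-dioxan-3-yl]ethoxy}diphenylsilane | C[Si](C)(C)C#CCCC[C@]1(OC)CC[C@@H](CCO[Si](c2ccccc2)(c2ccccc2)C(C)(C)C)OO1
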